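Labdane numbering is used: ring A = C1–C5 and C10, ring B = C5–C10. Retrosynthesis: the C19 CH2OAc goes back to a C19 nitrile. C9–C10 and C4–C5 are then cut together, which restores PhSO2 on C7 and a CO2–N(phthaloyl) group on C4 of an open chain.
The chain is cut at C6–C7 (allyl sulfone anion + allyl bromide), C3–C4 (cyanopropanoate alkylation), C5–C6 and C10–C20 (carboalumination, formaldehyde) and C1–C10 (acetylide + epichlorohydrin).
Forward: the C7–C9/C11–C17 sulfone comes from geraniol and the C1–C3/C5/C6/C10/C20 bromide from (R)-epichlorohydrin. They are joined, the C4 unit is added, and one radical cascade then closes ring A first and ring B last.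
Enabling feature: ring B is a cyclohexene whose C7=C8 bond lies next to the new C9–C10 bond, so closure at C9 leaves the radical on C8, beside C7, where a sulfonyl group can depart. C4 carries the oxidised carbon C19, which as C≡N stabilises the starting radical. The E-alkenes C5=C10 and C8=C9 are 1,5-related, as two 6-endo closures require.
Stereochemistry: C2 comes from (R)-epichlorohydrin. C4, C5, C9 and C10 come from the chair–chair cascade, steered by the equatorial C2–OTBS and the axial nitrile. The alkene geometries come from geraniol (13E), SeO2 oxidation and syn-carboalumination.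

Key step: step 13

Remark: compounds 17 and 20–24 are carried as mixtures of epimers at C7 (from 21 on also at C4), because both centres are erased in step 13. TBS = tert-butyldimethylsilyl.

Step 1
Reactants: 1 geraniol
Product: 2 geranyl TBS ether
Conditions: TBSCl, imidazole, DMF, 0 °C to rt
Reagents that add atoms: tert-butyldimethylsilyl chloride CC(C)(C)[Si](C)(C)Cl
Why: Routine silyl ether protection of a primary allylic alcohol, which touches neither the 2E alkene nor any stereocentre.

Step 2
Reactants: 2 geranyl TBS ether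
Product: 3 (2E,6E)-8-(TBSO)-2,6-dimethylocta-2,6-dien-1-ol
Conditions: SeO2 (cat.), t-BuOOH, CH2Cl2, 0 °C to rt
Reagents that add atoms: tert-butyl hydroperoxide CC(C)(C)OO
Why: Riley allylic oxidation (ene reaction, then [2,3]-shift) attacks the more electron-rich distal alkene at its E-methyl group, which fixes the E geometry of the future C8=C9 alkene.

Step 3
Reactants: 3 (2E,6E)-8-(TBSO)-2,6-dimethylocta-2,6-dien-1-ol
Product: 5 (2E,6E)-3,7-dimethyl-8-(phenylsulfonyl)octa-2,6-dien-1-yl TBS ether, via allylic bromide 4 (not isolated)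
Conditions: CBr4, PPh3, CH2Cl2, 0 °C; filter, concentrate; PhSO2Na, DMF, rt
Reagents that add atoms: carbon tetrabromide BrC(Br)(Br)Br (Br of 4); sodium benzenesulfinate [Na+].[O-]S(=O)c1ccccc1
Why: Appel bromination followed by SN2 S-alkylation of the sulfinate gives the primary allyl sulfone without allylic transposition.

Step 4
Reactants: 6 (R)-epichlorohydrin; 7 (trimethylsilyl)acetylene
Product: 9 (2R)-1-chloro-5-(trimethylsilyl)pent-4-yn-2-ol, via lithium acetylide 8 (not isolated)
Conditions: 7, n-BuLi, THF, −78 °C; BF3·OEt2; 6, −78 °C; aq. NaHCO3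
Reagents that add atoms: n-butyllithium [Li]CCCC (Li of 8)
Why: BF3-promoted alkynylation opens the epoxide at its unsubstituted carbon, so the C–O stereocentre (future C2) is carried over unchanged from 6 and the chloride stays in place at low temperature.

Step 5
Reactants: 9 (2R)-1-chloro-5-(trimethylsilyl)pent-4-yn-2-ol
Product: 10 TBS ether of 9
Conditions: TBSCl, imidazole, DMF, rt
Reagents that add atoms: tert-butyldimethylsilyl chloride CC(C)(C)[Si](C)(C)Cl
Why: Silyl ether protection of the secondary alcohol prevents epoxide re-closure and installs the group that later steers the cascade.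

Step 6
Reactants: 10 TBS ether of 9
Product: 11 (2R)-1-chloropent-4-yn-2-yl TBS ether
Conditions: K2CO3, MeOH, rt
Reagents that add atoms: none
Why: Base-catalysed methanolysis cleaves only the alkynyl C–Si bond, and the TBS ether and the primary chloride are inert under these conditions.

Step 7
Reactants: 11 (2R)-1-chloropent-4-yn-2-yl TBS ether
Product: 14 (2E,5R)-5-(TBSO)-6-chloro-3-methylhex-2-en-1-ol, via alkenylalane 12 (not isolated), via lithium alanate 13 (not isolated)
Conditions: Me3Al, Cp2ZrCl2 (cat.), CH2Cl2, 0 °C to rt; evaporate; n-BuLi, THF/hexane, −78 to 0 °C; (CH2O)n, rt; aq. Rochelle salt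
Reagents that add atoms: trimethylaluminium C[Al](C)C; n-butyllithium [Li]CCCC (Bu and Li of 13); paraformaldehyde, as formaldehyde C=O
Why: Negishi carboalumination adds CH3 and Al syn with Al at the terminus, and hydroxymethylation of the alanate proceeds with retention, which sets the E-trisubstituted C5=C10 alkene with C20 and C6 in place.

Step 8
Reactants: 14 (2E,5R)-5-(TBSO)-6-chloro-3-methylhex-2-en-1-ol
Product: 15 (2E,5R)-1-bromo-6-chloro-3-methylhex-2-en-5-yl TBS ether
Conditions: CBr4, PPh3, CH2Cl2, 0 °C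
Reagents that add atoms: carbon tetrabromide BrC(Br)(Br)Br
Why: The Appel reaction converts the primary allylic alcohol into the bromide under neutral conditions without loss of alkene geometry.

Step 9
Reactants: 5 allyl sulfone; 15 allylic bromide
Product: 17 (2E,6E,10E,13R)-13-(TBSO)-14-chloro-3,7,11-trimethyl-8-(phenylsulfonyl)tetradeca-2,6,10-trien-1-yl TBS ether, via lithiated sulfone 16 (not isolated)
Conditions: 5, n-BuLi, THF, −78 °C; 15, −78 to −40 °C
Reagents that add atoms: n-butyllithium [Li]CCCC (Li of 16)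
Why: The α-sulfonyl allyl carbanion is alkylated (sulfone-based terpene coupling) at its α-carbon by the allylic bromide, which is far more reactive than the β-branched chloride, and the new C7 centre may form as both epimers because it is erased in step 13.

Step 10
Reactants: 17 chloro sulfone; 18 ethyl 2-cyanopropanoate
Product: 21 ethyl (4R,6E,10E,14E)-4,16-bis(TBSO)-2-cyano-2,6,10,14-tetramethyl-9-(phenylsulfonyl)hexadeca-6,10,14-trienoate, via sodium cyanopropanoate 19 (not isolated), via primary iodide 20 (not isolated)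
Conditions: 18, NaH, DMF, 0 °C to rt; 17, NaI, 70 °C
Reagents that add atoms: sodium hydride [Na+].[H-] (Na of 19); sodium iodide [Na+].[I-] (I of 20)
Why: Finkelstein exchange is followed by SN2 alkylation of a soft, doubly stabilised carbanion that is too weakly basic to deprotonate the allyl sulfone, and C4 may form as both epimers because it is erased in step 13.

Step 11
Reactants: 21 cyano ester
Product: 23 (4R,6E,10E,14E)-4,16-bis(TBSO)-2-cyano-2,6,10,14-tetramethyl-9-(phenylsulfonyl)hexadeca-6,10,14-trienoic acid, via lithium carboxylate 22 (not isolated)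
Conditions: LiOH, THF/MeOH/H2O, 0 °C to rt; cold 0.5 M HCl to pH 4
Reagents that add atoms: lithium hydroxide [Li+].[OH-]
Why: Saponification of an ester activated by the α-cyano group runs at room temperature, where the nitrile, sulfone and silyl ethers persist and the quaternary cyano acid does not decarboxylate.

Step 12
Reactants: 23 cyano acid
Product: 24 N-(acyloxy)phthalimide of 23
Conditions: N-hydroxyphthalimide, DIC, DMAP (cat.), CH2Cl2, rt
Reagents that add atoms: N-hydroxyphthalimide O=C1c2ccccc2C(=O)N1O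
Why: Steglich-type carbodiimide esterification gives the redox-active ester, and the acid has no α-hydrogen, so ketene formation is excluded.

Step 13
Reactants: 24 N-(acyloxy)phthalimide
Product: 25 2α,15-bis(TBSO)labda-7,13E-diene-19-nitrile
Conditions: Ru(bpy)3(PF6)2 (2 mol %), Hantzsch ester (1.5 equiv), i-Pr2NEt (2 equiv), CH2Cl2 (0.005 M), blue LEDs, rt, argon
Reagents that add atoms: none
Why: Proposed new method: the photoreduced Ru(bpy)3 complex transfers one electron to the N-(acyloxy)phthalimide, which loses phthalimide anion and CO2 to leave the electrophilic tertiary α-cyano radical at C4; this adds to C5 of the electron-rich C5=C10 alkene, the nucleophilic tertiary C10 radical so formed adds to C9 of the allyl sulfone, and the C8 radical ejects PhSO2• from C7, which the Hantzsch ester reduces to sulfinate. The closest known reaction types are the photoredox decarboxylative allylation of N-(acyloxy)phthalimides by allyl sulfones (radical addition–fragmentation) and the all-6-endo radical polyene cyclisations started by α-carbonyl radicals from Mn(OAc)3; what is new is a sulfonyl group placed inside the forming ring as the terminator of such a cascade. Ring A closes 6-endo-trig (C4 to C5) and ring B closes last, also 6-endo-trig (C10 to C9), 5-exo attack being disfavoured in both cases because it would join two fully substituted carbons (C4–C10, C10–C8). A chair–chair array of the two E-alkenes gives anti addition across C5=C10 (H5 α, C20 β, trans-decalin) and puts C11 equatorial on C9 (H9 α); C2 selects the array, since its OTBS group stays equatorial (the other chair would hold it syn-axial to the C4 and C10 substituents), and at C4 the slim linear nitrile rather than the methyl group takes the axial β site beside C20. The step needs fragmentation of the C8 radical to outrun both its addition to C13=C14 and hydrogen capture, which the weak C7–S bond β to the radical, high dilution and the modest donor ability of the Hantzsch ester should secure, and fragmentation can place the ring B double bond only at C7=C8. Both C4 epimers and both C7 epimers of 24 converge on 25, because C4 becomes planar and C7 becomes sp2.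

Step 14
Reactants: 25 bicyclic nitrile
Product: 28 2α,15-bis(TBSO)labda-7,13E-dien-19-ol, via aluminium aldiminate 26 (not isolated), via aldehyde 27 (not isolated)
Conditions: i-Bu2AlH, toluene, −78 to 0 °C; aq. tartaric acid, rt; crude 27, NaBH4, MeOH, 0 °C
Reagents that add atoms: diisobutylaluminium hydride CC(C)C[AlH]CC(C)C (Al(i-Bu)2 of 26); water O (oxygen at C19)
Why: Hydride addition to the nitrile stops at the N-aluminated aldimine, hydrolysis gives a non-enolisable aldehyde and borohydride reduction gives the neopentyl alcohol, with C4 quaternary so that nothing can epimerise.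

Step 15
Reactants: 28 19-alcohol
Product: 29 19-acetoxy-2α,15-bis(TBSO)labda-7,13E-diene
Conditions: Ac2O, pyridine, DMAP (cat.), CH2Cl2, rt
Reagents that add atoms: acetic anhydride CC(=O)OC(C)=O
Why: DMAP-catalysed acetylation of the only free hydroxyl group places the acetate on C19 without any selectivity issue.

Step 16
Reactants: 29 bis-TBS acetate
Product: 30 19-acetoxylabda-7,13E-diene-2α,15-diol (target)
Conditions: HF·pyridine, pyridine, THF, 0 °C to rt
Reagents that add atoms: none
Why: Buffered fluoride desilylation frees both alcohols while the hindered neopentyl acetate persists and cannot migrate, since O2 (α) and C19 (β) lie on opposite faces of ring A.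

Compound list
1 | geraniol, (2E)-3,7-dimethylocta-2,6-dien-1-ol | CC(C)=CCC/C(C)=C/CO | starting material
2 | geranyl TBS ether | CC(C)=CCC/C(C)=C/CO[Si](C)(C)C(C)(C)C | intermediate
3 | (2E,6E)-8-(TBSO)-2,6-dimethylocta-2,6-dien-1-ol | OC/C(C)=C/CC/C(C)=C/CO[Si](C)(C)C(C)(C)C | intermediate
4 | (2E,6E)-8-bromo-3,7-dimethylocta-2,6-dien-1-yl TBS ether | BrC/C(C)=C/CC/C(C)=C/CO[Si](C)(C)C(C)(C)C | intermediate
5 | (2E,6E)-3,7-dimethyl-8-(phenylsulfonyl)octa-2,6-dien-1-yl TBS ether | O=S(=O)(C/C(C)=C/CC/C(C)=C/CO[Si](C)(C)C(C)(C)C)c1ccccc1 | intermediate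
6 | (R)-epichlorohydrin | ClC[C@H]1CO1 | starting material
7 | (trimethylsilyl)acetylene | C#C[Si](C)(C)C | starting material
8 | lithium (trimethylsilyl)acetylide | [Li]C#C[Si](C)(C)C | intermediate
9 | (2R)-1-chloro-5-(trimethylsilyl)pent-4-yn-2-ol | ClC[C@H](O)CC#C[Si](C)(C)C | intermediate
10 | (2R)-1-chloro-5-(trimethylsilyl)pent-4-yn-2-yl TBS ether | ClC[C@H](O[Si](C)(C)C(C)(C)C)CC#C[Si](C)(C)C | intermediate
11 | (2R)-1-chloropent-4-yn-2-yl TBS ether | ClC[C@H](O[Si](C)(C)C(C)(C)C)CC#C | intermediate
12 | (E)-alkenyl(dimethyl)alane from 11 (Al on C5, CH3 on C10) | ClC[C@H](O[Si](C)(C)C(C)(C)C)C/C(C)=C/[Al](C)C | intermediate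
13 | lithium (E)-alkenyl(butyl)dimethylalanate | [Li+].ClC[C@H](O[Si](C)(C)C(C)(C)C)C/C(C)=C/[Al-](C)(C)CCCC | intermediate
14 | (2E,5R)-5-(TBSO)-6-chloro-3-methylhex-2-en-1-ol | ClC[C@H](O[Si](C)(C)C(C)(C)C)C/C(C)=C/CO | intermediate
15 | (2E,5R)-1-bromo-6-chloro-3-methylhex-2-en-5-yl TBS ether | ClC[C@H](O[Si](C)(C)C(C)(C)C)C/C(C)=C/CBr | intermediate
16 | α-lithiated sulfone 5 | [Li]C(/C(C)=C/CC/C(C)=C/CO[Si](C)(C)C(C)(C)C)S(=O)(=O)c1ccccc1 | intermediate
17 | (2E,6E,10E,13R)-13-(TBSO)-14-chloro-3,7,11-trimethyl-8-(phenylsulfonyl)tetradeca-2,6,10-trien-1-yl TBS ether (both C8 epimers = labdane C7) | ClC[C@H](O[Si](C)(C)C(C)(C)C)C/C(C)=C/CC(/C(C)=C/CC/C(C)=C/CO[Si](C)(C)C(C)(C)C)S(=O)(=O)c1ccccc1 | intermediate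
18 | ethyl 2-cyanopropanoate (racemic) | CCOC(=O)C(C)C#N | starting material
19 | sodium salt of ethyl 2-cyanopropanoate | [Na+].CCOC(=O)[C-](C)C#N | intermediate
20 | primary iodide corresponding to 17 | IC[C@H](O[Si](C)(C)C(C)(C)C)C/C(C)=C/CC(/C(C)=C/CC/C(C)=C/CO[Si](C)(C)C(C)(C)C)S(=O)(=O)c1ccccc1 | intermediate
21 | ethyl (4R,6E,10E,14E)-4,16-bis(TBSO)-2-cyano-2,6,10,14-tetramethyl-9-(phenylsulfonyl)hexadeca-6,10,14-trienoate (epimers at C2 and C9) | CCOC(=O)C(C)(C#N)C[C@H](O[Si](C)(C)C(C)(C)C)C/C(C)=C/CC(/C(C)=C/CC/C(C)=C/CO[Si](C)(C)C(C)(C)C)S(=O)(=O)c1ccccc1 | intermediate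
22 | lithium carboxylate of 23 | [Li+].[O-]C(=O)C(C)(C#N)C[C@H](O[Si](C)(C)C(C)(C)C)C/C(C)=C/CC(/C(C)=C/CC/C(C)=C/CO[Si](C)(C)C(C)(C)C)S(=O)(=O)c1ccccc1 | intermediate
23 | (4R,6E,10E,14E)-4,16-bis(TBSO)-2-cyano-2,6,10,14-tetramethyl-9-(phenylsulfonyl)hexadeca-6,10,14-trienoic acid | OC(=O)C(C)(C#N)C[C@H](O[Si](C)(C)C(C)(C)C)C/C(C)=C/CC(/C(C)=C/CC/C(C)=C/CO[Si](C)(C)C(C)(C)C)S(=O)(=O)c1ccccc1 | intermediate
24 | 1,3-dioxoisoindolin-2-yl ester of 23 | O=C(ON1C(=O)c2ccccc2C1=O)C(C)(C#N)C[C@H](O[Si](C)(C)C(C)(C)C)C/C(C)=C/CC(/C(C)=C/CC/C(C)=C/CO[Si](C)(C)C(C)(C)C)S(=O)(=O)c1ccccc1 | intermediate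
25 | 2α,15-bis(TBSO)labda-7,13E-diene-19-nitrile (2R,4S,5R,9S,10R) | N#C[C@@]1(C)C[C@H](O[Si](C)(C)C(C)(C)C)C[C@]2(C)[C@@H](CC/C(C)=C/CO[Si](C)(C)C(C)(C)C)C(C)=CC[C@@H]12 | intermediate
26 | N-(diisobutylalumino)aldimine of 27 | CC(C)C[Al](CC(C)C)N=C[C@@]1(C)C[C@H](O[Si](C)(C)C(C)(C)C)C[C@]2(C)[C@@H](CC/C(C)=C/CO[Si](C)(C)C(C)(C)C)C(C)=CC[C@@H]12 | intermediate
27 | 2α,15-bis(TBSO)labda-7,13E-dien-19-al | O=C[C@@]1(C)C[C@H](O[Si](C)(C)C(C)(C)C)C[C@]2(C)[C@@H](CC/C(C)=C/CO[Si](C)(C)C(C)(C)C)C(C)=CC[C@@H]12 | intermediate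
28 | 2α,15-bis(TBSO)labda-7,13E-dien-19-ol | OC[C@@]1(C)C[C@H](O[Si](C)(C)C(C)(C)C)C[C@]2(C)[C@@H](CC/C(C)=C/CO[Si](C)(C)C(C)(C)C)C(C)=CC[C@@H]12 | intermediate
29 | 19-acetoxy-2α,15-bis(TBSO)labda-7,13E-diene | CC(=O)OC[C@@]1(C)C[C@H](O[Si](C)(C)C(C)(C)C)C[C@]2(C)[C@@H](CC/C(C)=C/CO[Si](C)(C)C(C)(C)C)C(C)=CC[C@@H]12 | intermediate
30 | 19-acetoxylabda-7,13E-diene-2α,15-diol (2R,4S,5R,9S,10R) | CC(=O)OC[C@@]1(C)C[C@H](O)C[C@]2(C)[C@@H](CC/C(C)=C/CO)C(C)=CC[C@@H]12 | target

Total step count: 16. Longest linear sequence: 13 steps (steps 4–16, from (R)-epichlorohydrin).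

Steps most likely to fail

1. Step 13. The C4 or C10 radical may be reduced or capture hydrogen before it cyclises. The chain may fold through the alternative chair, which would lose the control exerted by C2. The nitrile may not take the axial site cleanly. Released sulfonyl radicals may add back to the alkenes.
The fallback uses known chemistry only, sets out from 17 and rejoins the route at 28.
- The sulfone is removed reductively (PdCl2(dppp) cat., LiEt3BH, THF, 0 °C) to give the all-E chloro triene F1.
- Finkelstein exchange (NaI, acetone) gives the primary iodide F2.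
- Corey–Seebach alkylation with 2-lithio-2-methyl-1,3-dithiane gives the dithiane F3.
- MeI and CaCO3 in aqueous MeCN unmask the β-silyloxy methyl ketone F4.
- Corey–Chaykovsky methylenation (trimethylsulfonium iodide, NaH, DMSO/THF) gives the 2,2-disubstituted oxirane, from which the (4S)-epoxide F5 is separated from its C4 epimer.
- MeAlCl2 in CH2Cl2 at −78 °C then starts the classical epoxide-initiated cation–olefin bicyclisation. C5 displaces the epoxide oxygen at C4 with inversion, so C19 ends axial and already as CH2OH. The chair–chair fold with equatorial OTBS sets C5, C10 and C9, and ring B again closes last, giving 28.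
- In this variant the ring B alkene arises by proton loss, so positional isomers have to be removed by chromatography.

2. Step 10. Substitution at the β-branched carbon beside the bulky silyl ether may be too slow, so that elimination or silyl migration takes over.
The fallback replaces halide displacement by epoxide opening and lactonisation. It sets out from 17 and rejoins the route at 23.
- Bu4NF in THF removes both silyl groups to give the chlorohydrin diol F6.
- K2CO3 in MeOH closes the terminal epoxide F7.
- The sodium salt 19 in hot EtOH opens the epoxide at C3, and the C2 alkoxide closes onto the ester to give the α-cyano-α-methyl-γ-butyrolactone F8.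
- LiOH opens the lactone to the lithium hydroxy carboxylate F9.
- TBSCl and imidazole in DMF silylate all three oxygens to give the silyl ester bis-silyl ether F10.
- K2CO3 in aqueous MeOH/THF cleaves only the silyl ester, and mild acidification gives 23.

3. Step 7. The Lewis acidic aluminium/zirconium medium may attack the silyl ether. Methyl may be delivered in part to the wrong alkyne carbon. Capture of the alanate by paraformaldehyde may be inefficient.
The fallback builds the trisubstituted alkene by hydroalumination and cross-coupling instead of carbometalation. It sets out from 11 and rejoins the route at 14.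
- Deprotonation (n-BuLi) and addition to paraformaldehyde give the propargylic alcohol F11.
- Alkoxide-directed trans-hydroalumination with NaAlH2(OCH2CH2OMe)2, followed by I2, gives the (Z)-γ-iodo allylic alcohol F12.
- Me2CuLi in Et2O at 0 °C replaces iodine by methyl with retention of geometry and gives 14.

Further compounds
F1 | step 13 | (2E,6E,10E,13R)-13-(TBSO)-14-chloro-3,7,11-trimethyltetradeca-2,6,10-trien-1-yl TBS ether | ClC[C@H](O[Si](C)(C)C(C)(C)C)C/C(C)=C/CC/C(C)=C/CC/C(C)=C/CO[Si](C)(C)C(C)(C)C
F2 | step 13 | primary iodide corresponding to F1 | IC[C@H](O[Si](C)(C)C(C)(C)C)C/C(C)=C/CC/C(C)=C/CC/C(C)=C/CO[Si](C)(C)C(C)(C)C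
F3 | step 13 | 2-methyl-1,3-dithian-2-yl compound from F2 | CC1(SCCCS1)C[C@H](O[Si](C)(C)C(C)(C)C)C/C(C)=C/CC/C(C)=C/CC/C(C)=C/CO[Si](C)(C)C(C)(C)C
F4 | step 13 | (4R,6E,10E,14E)-4,16-bis(TBSO)-6,10,14-trimethylhexadeca-6,10,14-trien-2-one | CC(=O)C[C@H](O[Si](C)(C)C(C)(C)C)C/C(C)=C/CC/C(C)=C/CC/C(C)=C/CO[Si](C)(C)C(C)(C)C
F5 | step 13 | (S)-2-methyl-2-substituted oxirane from F4 (labdane C4 S, C2 R) | C1O[C@@]1(C)C[C@H](O[Si](C)(C)C(C)(C)C)C/C(C)=C/CC/C(C)=C/CC/C(C)=C/CO[Si](C)(C)C(C)(C)C
F6 | step 10 | (2E,6E,10E,13R)-14-chloro-3,7,11-trimethyl-8-(phenylsulfonyl)tetradeca-2,6,10-triene-1,13-diol | ClC[C@H](O)C/C(C)=C/CC(/C(C)=C/CC/C(C)=C/CO)S(=O)(=O)c1ccccc1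
F7 | step 10 | terminal epoxide from F6 | C1O[C@@H]1C/C(C)=C/CC(/C(C)=C/CC/C(C)=C/CO)S(=O)(=O)c1ccccc1
F8 | step 10 | α-cyano-α-methyl-γ-butyrolactone from F7 | N#CC1(C)C[C@H](OC1=O)C/C(C)=C/CC(/C(C)=C/CC/C(C)=C/CO)S(=O)(=O)c1ccccc1
F9 | step 10 | lithium salt of the ring-opened dihydroxy cyano acid | [Li+].[O-]C(=O)C(C)(C#N)C[C@H](O)C/C(C)=C/CC(/C(C)=C/CC/C(C)=C/CO)S(=O)(=O)c1ccccc1
F10 | step 10 | TBS ester of 23 | CC(C)(C)[Si](C)(C)OC(=O)C(C)(C#N)C[C@H](O[Si](C)(C)C(C)(C)C)C/C(C)=C/CC(/C(C)=C/CC/C(C)=C/CO[Si](C)(C)C(C)(C)C)S(=O)(=O)c1ccccc1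
F11 | step 7 | (5R)-5-(TBSO)-6-chlorohex-2-yn-1-ol | ClC[C@H](O[Si](C)(C)C(C)(C)C)CC#CCO
F12 | step 7 | (2Z,5R)-5-(TBSO)-6-chloro-3-iodohex-2-en-1-ol | ClC[C@H](O[Si](C)(C)C(C)(C)C)C/C(I)=C/CO
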